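Choose the vessel by one concentration. Substrate leaves by two routes: it closes to ring, first order, or pairs into open dimer, second order. Ring then interconverts with isomer of the product.

in all of them: substrate 0.80 M
- ochre: a single well-mixed tank run continuously and read at steady state, 4.0 h in it on average
- teal: a closed flask charged with all of it at once and left for 4.0 h; time 4.0 h
- amber: plug flow through a tube for 4.0 h, no back-mixing; time 4.0 h

* the set-up with the highest share of ring in all that became ring or open dimer or isomer of the product, at the outlet or at the end ("none" if the first two lie within 2 percentage points) (ochre / teal / amber / none)
* share of ring in all that became ring or open dimer or isomer of the product, at the outlet or at the end, ochre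
* share of ring in all that became ring or open dimer or isomer of the product, at the outlet or at the end, teal
* share of ring in all that became ring or open dimer or isomer of the product, at the outlet or at the end, amber

- percent here means substrate units held: one open dimer counts as two
- for a step with 2 of a species take k times the square, and two of it per event
- the stated concentrations are those of everything mixed, before any reaction; amounts are the same in each set-up
- run time (teal): 4.0 h

    substrate → ring (k1 = 2.11 × 10⁻⁴ /s)
    substrate + substrate ⇌ open dimer (K2 = 33.0 /M, k2 = 2.08 × 10⁻⁴ /M/s)
    ring ⇌ isomer of the product (K3 = 2.64, k3 = 3.25 × 10⁻⁴ /s)

Start with the bench rule: read the split at the start and hold it for the run. Substrate going to ring over substrate going to open dimer is 0.634 at the charge, so ring plus isomer of the product, the pool, gets 38.8% of what reacts.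

Now find the border. Define the crossover concentration, the [substrate] at which both routes use substrate equally (a selectivity factor in concentration units): 0.507 M. The charge is 1.58 times the crossover, so a batch starts on the open-dimer side and falls through the border, and the bench rule stops working there.

Solve both ends and join them. High [substrate] favours open dimer, low [substrate] favours the pool, and each small portion sends crossover/(crossover + [substrate]) to the pool. With open dimer kept as formed, and summed down to zero [substrate], my estimate of the pool is crossover times the natural log of one plus charge over crossover, which is 60.0% of the charge.

Ring and isomer relax in 0.430 h, short against 4.0 h, so take ring as 27.5% of the pool. My flask and tube share is 16.5%.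

The tank sits at a single [substrate]. Its balance, without dimer reversal, gives 0.160 M, below crossover. The pool then takes 76.0%, ring is 37.2% of the pool, and my tank share is 28.3%.

The forecast also picks ochre, with 28.8% for ochre, and 18.3% for teal and amber, each above my figure: “Treat the tube and the flask as identical, since both give the same time course at constant density”.

The simulation gives ochre as best: ochre 28.8%, teal 18.5%, amber 18.5%. Teal's answer has moved 5 points, past the forecast's range, at a charge of 0.331 M below or 1.80 M above. In teal, the pool stands at 59.8% of the charge against the 60.0% from crossover, and ring is 30.1% of that pool against my 27.5%, so my gap lies in the ring fraction.

Recharge the amber tube at 2.0 M: crossover gives a pool of 40.5% and a ring share of 11.1%. The run gives a pool of 41.9% and a ring share of 12.9%.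

The numbers of this flask stand for no real mixture, and the outcome is calculated.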